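**Retrosynthetic overview**
1. The target is numbered as a 1-oxaspiro[4.4]nona-2,7-diene: a 5-aryl-3(2H)-furanone (O1, C2–C4) spiro-fused at C5 to a fully oxygenated cyclopentenone (C6–C9).
2. Key disconnection: a formal (3+2) annulation of α-ketol 11 with arylpropynethioate 15 that makes O1–C2 (oxa-Michael) and C4–C5 (Dieckmann-type C-acylation) in one pot. It is possible because the spiro atom C5 is at once the carbinol carbon of O1 and the α-carbon of the C9 ring ketone (a 1,2-C,O-bis-nucleophile), while C2–C3–C4 of the furanone has the oxidation level of a β-aryl ynoyl 1,3-bis-electrophile.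
3. The cyclopentenone (C5–C9, with O1 already on C5) comes from furan 6 in one flask: Achmatowicz-type oxidation, then a ring-contracting, catalyst-controlled intramolecular aldol of the hydroxy ketone onto the α-keto ester, which sets C6.
4. Furan 6 (furan C2–C5 become C6–C9; its CH2OH becomes C5/O1) is made from dimethyl diglycolate and dimethyl oxalate; 15 comes from a silyl-protected 4-hydroxybenzaldehyde.
5. Order of ring formation: sacrificial furan, then cyclopentenone, then furanone (key step); the C6 silyl ether steers the new C5 centre and is removed last.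

Key step: step 10

Remark: C5 of 9–11 is planarised in the key step, so only the C1 configuration of 9 matters. The cis-1,5-diol is drawn as the expected zinc-chelated aldol product. Which antipode of the ProPhenol ligand delivers (1S)-9 would have to be established on this new substrate (both antipodes are commercial).

**Step 1**
Reactants: 1 dimethyl diglycolate; 2 dimethyl oxalate
Product: 3 dimethyl 3,4-dihydroxyfuran-2,5-dicarboxylate
Conditions: NaOMe (2.2 equiv), MeOH, reflux; then aq. HCl
Reagents that add atoms: none
Why: A double Claisen (Hinsberg-type) condensation of the two activated methylene groups of the diglycolate with the oxalate should close the aromatic 3,4-dihydroxyfuran; no stereocentre is formed.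

**Step 2**
Reactants: 3 dimethyl 3,4-dihydroxyfuran-2,5-dicarboxylate
Product: 4 dimethyl 3,4-dimethoxyfuran-2,5-dicarboxylate
Conditions: Me2SO4, K2CO3, acetone, reflux
Reagents that add atoms: dimethyl sulfate, COS(=O)(=O)OC
Why: Williamson O-methylation of the two acidic enolic hydroxyl groups should be clean because C-alkylation would destroy the furan aromaticity.

**Step 3**
Reactants: 4 dimethyl 3,4-dimethoxyfuran-2,5-dicarboxylate
Product: 5 3,4-dimethoxy-5-(methoxycarbonyl)furan-2-carboxylic acid
Conditions: KOH (1.0 equiv), MeOH/THF/H2O, 0 °C; then aq. HCl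
Reagents that add atoms: potassium hydroxide, [K+].[OH-]
Why: Mono-saponification of a symmetric diester should stop after one ester because the carboxylate formed deactivates the second ester through the furan.

**Step 4**
Reactants: 5 3,4-dimethoxy-5-(methoxycarbonyl)furan-2-carboxylic acid
Product: 6 methyl 5-(hydroxymethyl)-3,4-dimethoxyfuran-2-carboxylate
Conditions: BH3·SMe2, THF, 0 °C → rt; MeOH quench
Reagents that add atoms: none
Why: Borane reduces a carboxylic acid much faster than an ester, so only the acid should be taken to the primary alcohol.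

**Step 5**
Reactants: 6 methyl 5-(hydroxymethyl)-3,4-dimethoxyfuran-2-carboxylate
Product: 9 methyl (1S,5R)-1,5-dihydroxy-2,3-dimethoxy-4-oxocyclopent-2-ene-1-carboxylate, via open-chain hydroxy enetrione 7 (not isolated), via pyranone hemiketal 8 (not isolated)
Conditions: dimethyldioxirane (DMDO, 1.1 equiv), acetone, −20 → 0 °C; volatiles removed in vacuo; then the appropriate enantiomer of 2,6-bis[[2-(hydroxydiphenylmethyl)pyrrolidin-1-yl]methyl]-4-methylphenol (ProPhenol ligand, 10 mol%), Et2Zn (20 mol%), 4 Å MS, THF, −20 °C
Reagents that add atoms: dimethyldioxirane, CC1(C)OO1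
Why: Proposed new method: Achmatowicz-type oxidation of the electron-rich furan by the dioxirane (acetone as the only by-product) should give the (Z)-enetrione 7, which rests as its ring-chain tautomer, hemiketal 8; the dinuclear zinc complex formed from Et2Zn and the ProPhenol ligand should then draw this equilibrium back through 7 by binding the α-hydroxy ketone end as a zinc enediolate while its second zinc activates the chelating α-keto ester, so that aldol addition of the CH(OH) carbon to the keto carbonyl closes the five-membered ring and sets C1 under catalyst control, with both oxygens held on zinc accounting for the cis-diol; the closest known reaction types are the base-mediated ring contraction of Achmatowicz pyranones to 4,5-dihydroxycyclopentenones and the direct aldol addition of α-hydroxy ketones to aldehydes under the same zinc catalyst.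

**Step 6**
Reactants: 9 methyl (1S,5R)-1,5-dihydroxy-2,3-dimethoxy-4-oxocyclopent-2-ene-1-carboxylate
Product: 10 methyl (1S,5R)-2,3-dimethoxy-4-oxo-1,5-bis(triethylsilyloxy)cyclopent-2-ene-1-carboxylate
Conditions: TESOTf (2.5 equiv), 2,6-lutidine, CH2Cl2, −78 → 0 °C
Reagents that add atoms: triethylsilyl trifluoromethanesulfonate, CC[Si](CC)(CC)OS(=O)(=O)C(F)(F)F
Why: The silyl triflate should silylate both the secondary and the hindered tertiary hydroxyl without touching the stereocentres, and capping the tertiary oxygen blocks retro-aldol opening in all later basic steps.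

**Step 7**
Reactants: 10 methyl (1S,5R)-2,3-dimethoxy-4-oxo-1,5-bis(triethylsilyloxy)cyclopent-2-ene-1-carboxylate
Product: 11 methyl (1S,5R)-5-hydroxy-2,3-dimethoxy-4-oxo-1-(triethylsilyloxy)cyclopent-2-ene-1-carboxylate
Conditions: PPTS (0.2 equiv), MeOH/CH2Cl2, 0 °C
Reagents that add atoms: none
Why: Acid-catalysed methanolysis should cleave the secondary silyl ether well before the more hindered tertiary one.

**Step 8**
Reactants: 12 4-(tert-butyldimethylsilyloxy)benzaldehyde
Product: 13 tert-butyl[4-(2,2-dibromoethenyl)phenoxy]dimethylsilane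
Conditions: CBr4, PPh3, CH2Cl2, 0 °C
Reagents that add atoms: carbon tetrabromide, BrC(Br)(Br)Br
Why: Corey–Fuchs dibromo-olefination (Wittig-type) of an aryl aldehyde is reliable and leaves the aryl silyl ether untouched.

**Step 9**
Reactants: 13 tert-butyl[4-(2,2-dibromoethenyl)phenoxy]dimethylsilane
Product: 15 S-ethyl 3-[4-(tert-butyldimethylsilyloxy)phenyl]prop-2-ynethioate, via lithium arylacetylide 14 (not isolated)
Conditions: n-BuLi (2.1 equiv), THF, −78 °C; then EtSC(O)Cl, −78 °C → rt
Reagents that add atoms: S-ethyl chlorothioformate, CCSC(Cl)=O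
Why: The second stage of the Corey–Fuchs sequence should give the lithium acetylide, which is acylated at the carbonyl of the chlorothioformate with loss of chloride.

**Step 10**
Reactants: 11 methyl (1S,5R)-5-hydroxy-2,3-dimethoxy-4-oxo-1-(triethylsilyloxy)cyclopent-2-ene-1-carboxylate; 15 S-ethyl 3-[4-(tert-butyldimethylsilyloxy)phenyl]prop-2-ynethioate
Product: 18 methyl (5S,6R)-2-[4-(tert-butyldimethylsilyloxy)phenyl]-7,8-dimethoxy-4,9-dioxo-6-(triethylsilyloxy)-1-oxaspiro[4.4]nona-2,7-diene-6-carboxylate, via enol ether thioester 16 (not isolated), via lithium enolate 17 (not isolated)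
Conditions: PMe3 (0.2 equiv), THF, 0 °C → rt; then LiN(SiMe3)2 (1.2 equiv), −78 → −30 °C; AcOH, −78 °C
Reagents that add atoms: none
Why: Proposed new method: PMe3 adds to ynethioate 15 and the phosphonium allenolate deprotonates the C5 hydroxyl of 11, whose oxygen adds to the aryl-bearing alkyne carbon (O1–C2) to give enol ether 16; LiN(SiMe3)2 then removes the C5–H next to the ring ketone, and enolate 17 attacks the thioester carbonyl with loss of ethanethiolate (C4–C5), which closes the furanone and creates the spiro centre. The closest known chemistry is the Fiesselmann-type hetero-Michael/Dieckmann annulation of α-hydroxy or α-mercapto esters with alkynoates, together with the trialkylphosphine-catalysed addition of alcohols to alkynoates; new here is an α-ketol donor whose C-acylation gives a quaternary, non-enolisable centre. The only ring closed is the furanone, by 5-exo-trig acyl substitution of the ketone enolate on the tethered thioester, the O–C bond being made intermolecularly. The C5 stereocentre is set in this C-acylation under control of C6: the acyl carbon should enter anti to the bulky triethylsilyloxy group, on the face of the CO2Me group and helped by lithium bridging the two carbonyls, so that O1 ends cis to the C6 oxygen as in the target, the earlier C5 configuration being erased in the planar enolate. The step needs conjugate O-addition instead of O-acylation (secured by the weakly acylating but strongly Michael-accepting thioester and by nucleophilic catalysis without a standing alkoxide, which also limits silyl migration), C-acylation instead of O-acylation of the enolate (secured by the five-membered tether, the unreactive alkene isomer of 16 equilibrating through reversible thiolate or phosphine addition), and irreversibility (ethanethiolate is too poor a nucleophile for retro-Claisen cleavage, and β-elimination of the silyloxy group from 17 would have to give an antiaromatic cyclopentadienone).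

**Step 11**
Reactants: 18 methyl (5S,6R)-2-[4-(tert-butyldimethylsilyloxy)phenyl]-7,8-dimethoxy-4,9-dioxo-6-(triethylsilyloxy)-1-oxaspiro[4.4]nona-2,7-diene-6-carboxylate
Product: 19 methyl (5S,6R)-6-hydroxy-2-(4-hydroxyphenyl)-7,8-dimethoxy-4,9-dioxo-1-oxaspiro[4.4]nona-2,7-diene-6-carboxylate
Conditions: HF·pyridine, pyridine/THF, 0 °C → rt
Reagents that add atoms: none
Why: Buffered acidic fluoride should cleave both the aryl and the tertiary silyl ether while avoiding any base, which would open the tertiary aldol by retro-aldol cleavage and scramble both stereocentres.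

**Compound list**
1 | dimethyl diglycolate (dimethyl 2,2'-oxydiacetate) | COC(=O)COCC(=O)OC | starting material
2 | dimethyl oxalate | COC(=O)C(=O)OC | starting material
3 | dimethyl 3,4-dihydroxyfuran-2,5-dicarboxylate | COC(=O)c1oc(C(=O)OC)c(O)c1O | intermediate
4 | dimethyl 3,4-dimethoxyfuran-2,5-dicarboxylate | COC(=O)c1oc(C(=O)OC)c(OC)c1OC | intermediate
5 | 3,4-dimethoxy-5-(methoxycarbonyl)furan-2-carboxylic acid | COC(=O)c1oc(C(=O)O)c(OC)c1OC | intermediate
6 | methyl 5-(hydroxymethyl)-3,4-dimethoxyfuran-2-carboxylate | COC(=O)c1oc(CO)c(OC)c1OC | intermediate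
7 | methyl (Z)-6-hydroxy-3,4-dimethoxy-2,5-dioxohex-3-enoate (open-chain hydroxy enetrione, not isolated) | COC(=O)C(=O)/C(OC)=C(OC)\C(=O)CO | intermediate
8 | methyl 2-hydroxy-3,4-dimethoxy-5-oxo-5,6-dihydro-2H-pyran-2-carboxylate (racemic hemiketal, ring-chain tautomer of 7, not isolated) | COC(=O)C1(O)OCC(=O)C(OC)=C1OC | intermediate
9 | methyl (1S,5R)-1,5-dihydroxy-2,3-dimethoxy-4-oxocyclopent-2-ene-1-carboxylate (cis-diol; C1 becomes C6 of the target, where the same spatial arrangement is named R) | COC(=O)[C@@]1(O)C(OC)=C(OC)C(=O)[C@@H]1O | intermediate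
10 | methyl (1S,5R)-2,3-dimethoxy-4-oxo-1,5-bis(triethylsilyloxy)cyclopent-2-ene-1-carboxylate | COC(=O)[C@@]1(O[Si](CC)(CC)CC)C(OC)=C(OC)C(=O)[C@@H]1O[Si](CC)(CC)CC | intermediate
11 | methyl (1S,5R)-5-hydroxy-2,3-dimethoxy-4-oxo-1-(triethylsilyloxy)cyclopent-2-ene-1-carboxylate | COC(=O)[C@@]1(O[Si](CC)(CC)CC)C(OC)=C(OC)C(=O)[C@@H]1O | intermediate
12 | 4-(tert-butyldimethylsilyloxy)benzaldehyde | O=Cc1ccc(O[Si](C)(C)C(C)(C)C)cc1 | starting material
13 | tert-butyl[4-(2,2-dibromoethenyl)phenoxy]dimethylsilane | BrC(Br)=Cc1ccc(O[Si](C)(C)C(C)(C)C)cc1 | intermediate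
14 | lithium [4-(tert-butyldimethylsilyloxy)phenyl]acetylide (not isolated) | [Li]C#Cc1ccc(O[Si](C)(C)C(C)(C)C)cc1 | intermediate
15 | S-ethyl 3-[4-(tert-butyldimethylsilyloxy)phenyl]prop-2-ynethioate | CCSC(=O)C#Cc1ccc(O[Si](C)(C)C(C)(C)C)cc1 | intermediate
16 | enol ether thioester: S-ethyl (Z)-3-aryl-3-(cyclopentenyloxy)prop-2-enethioate from addition of the C5 oxygen of 11 to C3 of 15 (ring configuration as in 11; not isolated) | COC(=O)[C@@]1(O[Si](CC)(CC)CC)C(OC)=C(OC)C(=O)[C@@H]1O/C(=C\C(=O)SCC)c1ccc(O[Si](C)(C)C(C)(C)C)cc1 | intermediate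
17 | lithium enolate of 16 (ring ketone oxygen lithiated, former C5 planar, silyloxy-bearing stereocentre retained; not isolated) | [Li+].COC(=O)[C@@]1(O[Si](CC)(CC)CC)C(OC)=C(OC)C([O-])=C1O/C(=C\C(=O)SCC)c1ccc(O[Si](C)(C)C(C)(C)C)cc1 | intermediate
18 | methyl (5S,6R)-2-[4-(tert-butyldimethylsilyloxy)phenyl]-7,8-dimethoxy-4,9-dioxo-6-(triethylsilyloxy)-1-oxaspiro[4.4]nona-2,7-diene-6-carboxylate | COC(=O)[C@@]1(O[Si](CC)(CC)CC)C(OC)=C(OC)C(=O)[C@]12OC(c1ccc(O[Si](C)(C)C(C)(C)C)cc1)=CC2=O | intermediate
19 | methyl (5S,6R)-6-hydroxy-2-(4-hydroxyphenyl)-7,8-dimethoxy-4,9-dioxo-1-oxaspiro[4.4]nona-2,7-diene-6-carboxylate | COC(=O)[C@@]1(O)C(OC)=C(OC)C(=O)[C@]12OC(c1ccc(O)cc1)=CC2=O | target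

**Step count and risks**
Total step count: 11. Longest linear sequence: 9 steps (steps 1–7, 10, 11); steps 8–9 form the side branch.

Steps most likely to fail:

1. Step 10 (key step, labelled). Processes that may go wrong:
   - acyl substitution at the thioester by the transient alkoxide, which would lead on to the regioisomeric spiro-butenolide;
   - phosphine-mediated α-addition of the alcohol instead of β-addition;
   - migration of the triethylsilyl group from the tertiary to the secondary oxygen within that alkoxide;
   - entry of the acyl carbon on the wrong face of the enolate.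

   Fallback (known chemistry, sets out from 11 and 12, rejoins at 18): Dess–Martin oxidation of ketol 11 should give methyl (1R)-2,3-dimethoxy-4,5-dioxo-1-(triethylsilyloxy)cyclopent-2-ene-1-carboxylate F1. Addition of HC≡CMgBr to aldehyde 12 should give racemic 1-[4-(tert-butyldimethylsilyloxy)phenyl]prop-2-yn-1-ol F2. Double deprotonation of F2 (n-BuLi, 2 equiv, THF, −78 °C) and addition to the more electrophilic C5 ketone of F1, anti to the α-silyloxy group, should give the ynediol F3. MnO2 should oxidise only its benzylic propargylic alcohol to the hydroxy ynone F4. Conjugate addition of Et2NH should give the enaminone F5, and aqueous AcOH should hydrolyse it and cyclodehydrate the resulting hydroxy 1,3-diketone to the 3(2H)-furanone 18. Here the C5 centre is set by nucleophilic addition to a ketone next to the C6 stereocentre, a better-understood mode of 1,2-induction.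

2. Step 5 (labelled). Processes that may go wrong:
   - insufficient enantio- or diastereocontrol in the aldol ring contraction (a minor diastereomer could carry the opposite C1 configuration and must be removed);
   - reversibility of the aldol;
   - Claisen-type closure of the enediolate on the ester carbonyl, draining material to a dihydroxy-dimethoxybenzoquinone;
   - poisoning of the zinc catalyst by residues of the oxidation stage.

   Fallback (sets out from 6, rejoins at 9): the dimethyldioxirane oxidation of 6 is run as in step 5 to the equilibrating 7/8 mixture. After evaporation, catalytic Et3N in CH2Cl2 at 0 °C should give racemic methyl 1,5-dihydroxy-2,3-dimethoxy-4-oxocyclopent-2-ene-1-carboxylate F6 by the known base-mediated ring contraction. Preparative chromatography on a chiral stationary phase (supercritical CO2/MeOH) should then deliver (1S,5R)-9.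

3. Step 7. Process that may go wrong: loss of site-selectivity in the acidic mono-desilylation (cleavage of both silyl ethers or of the tertiary one).

   Fallback (sets out from 9, rejoins at 11): selective acylation of the secondary hydroxyl with (ClCH2CO)2O/pyridine at −20 °C should give methyl (1S,5R)-5-(chloroacetoxy)-1-hydroxy-2,3-dimethoxy-4-oxocyclopent-2-ene-1-carboxylate F7. TESOTf/2,6-lutidine should then give methyl (1S,5R)-5-(chloroacetoxy)-2,3-dimethoxy-4-oxo-1-(triethylsilyloxy)cyclopent-2-ene-1-carboxylate F8. Thiourea/NaHCO3 in EtOH should remove the chloroacetate under near-neutral conditions to give 11.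

**Further compounds**
F1 | step 10 | methyl (1R)-2,3-dimethoxy-4,5-dioxo-1-(triethylsilyloxy)cyclopent-2-ene-1-carboxylate | COC(=O)[C@@]1(O[Si](CC)(CC)CC)C(OC)=C(OC)C(=O)C1=O
F2 | step 10 | 1-[4-(tert-butyldimethylsilyloxy)phenyl]prop-2-yn-1-ol (racemic) | C#CC(O)c1ccc(O[Si](C)(C)C(C)(C)C)cc1
F3 | step 10 | methyl (1S,5R)-5-hydroxy-5-{3-hydroxy-3-[4-(tert-butyldimethylsilyloxy)phenyl]prop-1-yn-1-yl}-2,3-dimethoxy-4-oxo-1-(triethylsilyloxy)cyclopent-2-ene-1-carboxylate (epimers at the benzylic carbinol) | COC(=O)[C@@]1(O[Si](CC)(CC)CC)C(OC)=C(OC)C(=O)[C@@]1(O)C#CC(O)c1ccc(O[Si](C)(C)C(C)(C)C)cc1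
F4 | step 10 | methyl (1S,5R)-5-hydroxy-2,3-dimethoxy-4-oxo-5-{3-oxo-3-[4-(tert-butyldimethylsilyloxy)phenyl]prop-1-yn-1-yl}-1-(triethylsilyloxy)cyclopent-2-ene-1-carboxylate | COC(=O)[C@@]1(O[Si](CC)(CC)CC)C(OC)=C(OC)C(=O)[C@@]1(O)C#CC(=O)c1ccc(O[Si](C)(C)C(C)(C)C)cc1
F5 | step 10 | methyl (1S,5R)-5-{1-(diethylamino)-3-oxo-3-[4-(tert-butyldimethylsilyloxy)phenyl]prop-1-en-1-yl}-5-hydroxy-2,3-dimethoxy-4-oxo-1-(triethylsilyloxy)cyclopent-2-ene-1-carboxylate | COC(=O)[C@@]1(O[Si](CC)(CC)CC)C(OC)=C(OC)C(=O)[C@@]1(O)C(N(CC)CC)=CC(=O)c1ccc(O[Si](C)(C)C(C)(C)C)cc1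
F6 | step 5 | racemic methyl 1,5-dihydroxy-2,3-dimethoxy-4-oxocyclopent-2-ene-1-carboxylate | COC(=O)C1(O)C(O)C(=O)C(OC)=C1OC
F7 | step 7 | methyl (1S,5R)-5-(chloroacetoxy)-1-hydroxy-2,3-dimethoxy-4-oxocyclopent-2-ene-1-carboxylate | COC(=O)[C@@]1(O)C(OC)=C(OC)C(=O)[C@@H]1OC(=O)CCl
F8 | step 7 | methyl (1S,5R)-5-(chloroacetoxy)-2,3-dimethoxy-4-oxo-1-(triethylsilyloxy)cyclopent-2-ene-1-carboxylate | COC(=O)[C@@]1(O[Si](CC)(CC)CC)C(OC)=C(OC)C(=O)[C@@H]1OC(=O)CCl
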